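Ring B of the bicyclo[3.3.1]nonane (C1, C9, C5, C6, C7, C8) is cut at C5–C6 and C1–C8, which lifts the C6–C7–C8 bridge off the phloroglucinol-derived ring A (C1 to C5 plus C9) as an enantiopure ten-carbon hydroxy iodide carrying C7. The key step rejoins both ends in one flask: C-alkylation of a 2,4-diacyl-6-prenylphloroglucinol at C5, then ionisation of the tertiary alcohol and capture of the C8 cation by C1. It exploits the 1,3-relation of C1 and C5 across the C9 carbonyl and, because C1 and C3 carry identical acyl groups, a prochiral C5: the C7 stereocentre alone sets C1 and C5. The extra C3 acyl group is then exchanged for the side chain.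

Key step: step 8

Assumption: the enolised trione is handled as the 2-oxo-4-hydroxy tautomer drawn for the target (the tautomers interconvert), and the target numbering C1 to C9 of the bicyclo[3.3.1]nonane is used for the corresponding atoms of every intermediate.

Step 1
Reactants: 1 (R)-2-methylbutanoic acid (2.1 equiv); 2 phloroglucinol
Product: 4 2,4-bis[(2R)-2-methylbutanoyl]phloroglucinol, via (R)-2-methylbutanoyl chloride 3 (not isolated)
Conditions: (COCl)2, DMF (cat.), CH2Cl2, 0 °C to rt; then 2, AlCl3, PhNO2, 0 °C to rt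
Reagents that add atoms: none
Why: Twofold Friedel–Crafts acylation of the electron-rich triol by the acid chloride made in the flask should stop at the 2,4-diacyl stage because the ring is then deactivated, and the α-stereocentres should not be enolised under these cold Lewis-acidic conditions.

Step 2
Reactants: 4 2,4-bis[(2R)-2-methylbutanoyl]phloroglucinol
Product: 5 2,4-bis[(2R)-2-methylbutanoyl]-6-(3-methylbut-2-en-1-yl)phloroglucinol
Conditions: prenyl bromide (1.0 equiv), KOH (aq.), 0 °C
Reagents that add atoms: prenyl bromide, CC(C)=CCBr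
Why: C-Prenylation of the phloroglucinolate in water (aromatic C-alkylation of an ambident phenolate, oxygen being shielded by hydrogen bonding) can occur only at the single unsubstituted ring carbon, the future C5.

Step 3
Reactants: 6 (S)-4-benzyloxazolidin-2-one; 7 3-methylbut-2-enoyl chloride
Product: 8 (S)-4-benzyl-3-(3-methylbut-2-enoyl)oxazolidin-2-one
Conditions: n-BuLi, THF, −78 °C; then 7, −78 to 0 °C
Reagents that add atoms: none
Why: N-Acylation of the oxazolidinone deprotonated with n-BuLi by the acid chloride is the standard loading of the Evans auxiliary.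

Step 4
Reactants: 8 (S)-4-benzyl-3-(3-methylbut-2-enoyl)oxazolidin-2-one
Product: 9 (S)-4-benzyl-3-[(2S)-5-methyl-2-(prop-1-en-2-yl)hex-4-enoyl]oxazolidin-2-one
Conditions: NaN(SiMe3)2, THF, −78 °C; prenyl bromide, −78 to −40 °C
Reagents that add atoms: prenyl bromide, CC(C)=CCBr
Why: γ-Deprotonation gives the chelated dienolate, which prenyl bromide alkylates at the α-carbon on the face opposite the benzyl group (deconjugative Evans alkylation), setting the (2S) centre that becomes C7 of the target.

Step 5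
Reactants: 9 (S)-4-benzyl-3-[(2S)-5-methyl-2-(prop-1-en-2-yl)hex-4-enoyl]oxazolidin-2-one
Product: 11 (S)-4-benzyl-3-[(2S)-2-(2-hydroxypropan-2-yl)-5-methylhex-4-enoyl]oxazolidin-2-one, via organomercurial 10 (not isolated)
Conditions: Hg(OAc)2, THF–H2O, 0 °C; then NaBH4, NaOH (aq.), 0 °C
Reagents that add atoms: water, O
Why: Oxymercuration–demercuration should hydrate the 1,1-disubstituted isopropenyl group in Markovnikov fashion much faster than the trisubstituted prenyl group, which turns the future C8 into a tertiary carbinol without touching the adjacent stereocentre.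

Step 6
Reactants: 11 (S)-4-benzyl-3-[(2S)-2-(2-hydroxypropan-2-yl)-5-methylhex-4-enoyl]oxazolidin-2-one
Product: 12 (2R)-2-(2-hydroxypropan-2-yl)-5-methylhex-4-en-1-ol
Conditions: LiBH4, MeOH (1 equiv), THF, 0 °C
Reagents that add atoms: none
Why: LiBH4 cleaves the N-acyl oxazolidinone reductively (standard auxiliary removal) to the primary alcohol and returns 6, with no effect on the stereocentre or the alkene.

Step 7
Reactants: 12 (2R)-2-(2-hydroxypropan-2-yl)-5-methylhex-4-en-1-ol
Product: 13 (3S)-3-(iodomethyl)-2,6-dimethylhept-5-en-2-ol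
Conditions: I2, PPh3, imidazole, CH2Cl2, 0 °C
Reagents that add atoms: iodine, II
Why: Appel-type iodination should convert only the primary alcohol, since an alkoxyphosphonium ion of the tertiary alcohol cannot undergo SN2 displacement.

Step 8
Reactants: 5 2,4-bis[(2R)-2-methylbutanoyl]-6-(3-methylbut-2-en-1-yl)phloroglucinol; 13 (3S)-3-(iodomethyl)-2,6-dimethylhept-5-en-2-ol
Product: 15 (1R,5S,7R)-4-hydroxy-8,8-dimethyl-1,3-bis[(2R)-2-methylbutanoyl]-5,7-bis(3-methylbut-2-en-1-yl)bicyclo[3.3.1]non-3-ene-2,9-dione, via C5-alkylated cyclohexadienone 14 (not isolated)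
Conditions: NaOMe (2 equiv), MeOH, 60 °C; AcOH (1 equiv), solvent exchange to CH2Cl2; BF3·OEt2, 2,6-di-tert-butylpyridine, −78 to −20 °C
Reagents that add atoms: none
Why: The dianion of 5 is alkylated at C5, the only ring carbon without an acyl group, by SN2 displacement of iodide from 13 (alkylative dearomatization, as in the C-alkylation of acylphloroglucinols to lupulone-type cyclohexadienones), which forms C5–C6 and should give 14 as a single compound because C5, flanked by two identical acyl-bearing arms, is not yet a stereocentre. BF3·OEt2 buffered with the hindered pyridine then ionises the tertiary alcohol and the C8 cation is captured by an acyl-bearing enol carbon to form C1–C8, the closest known reaction types being the Lewis-acid SN1 tert-alkylation of 1,3-dicarbonyl enols by tertiary alcohols and the cation–enol closures used for bicyclo[3.3.1]nonane cores. Ring B (C1, C9, C5, C6, C7, C8) closes in a 6-(enolendo)-exo-trig mode through a chair. C1 and C5 are set together by C7: only the enol carbon that lets the C7 prenyl group lie equatorial, on the exo face away from ring A, can reach C8 in the chair, whereas closure at the mirror-related carbon would force that group axially into ring A. The step needs carbon rather than oxygen alkylation at C5, favoured by the protic solvent and the soft iodide, and carbon rather than oxygen capture of the cation, which should follow because the tertiary enol ether from O-capture re-ionises under the Lewis acid while the C–C bond does not. The buffer keeps the prenyl groups unprotonated and makes any proton loss from the cation irreversible, so C7 cannot be scrambled.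

Step 9
Reactants: 15 (1R,5S,7R)-4-hydroxy-8,8-dimethyl-1,3-bis[(2R)-2-methylbutanoyl]-5,7-bis(3-methylbut-2-en-1-yl)bicyclo[3.3.1]non-3-ene-2,9-dione
Product: 18 (1S,5S,7R)-4-hydroxy-8,8-dimethyl-1-[(2R)-2-methylbutanoyl]-5,7-bis(3-methylbut-2-en-1-yl)bicyclo[3.3.1]non-3-ene-2,9-dione, via 3-chloro triketone 16 (not isolated), via 3-chloro enol 17 (not isolated)
Conditions: NaH, THF, 0 °C; N-chlorosuccinimide, −78 °C; K2CO3 (cat.), MeOH, 0 °C; then Zn, AcOH, rt
Reagents that add atoms: none
Why: Chlorination of the triketone enolate at C3 turns the C3 acyl group into part of a non-enolisable tricarbonyl that methoxide should cleave by retro-Claisen reaction (haloform-type deacylation, the C1 acyl group being safe because its loss would need a bridgehead carbanion), and Zn then reduces the α-chloro-β-diketone to the C3–H enol.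

Step 10
Reactants: 18 (1S,5S,7R)-4-hydroxy-8,8-dimethyl-1-[(2R)-2-methylbutanoyl]-5,7-bis(3-methylbut-2-en-1-yl)bicyclo[3.3.1]non-3-ene-2,9-dione
Product: 19 (1S,5S,7R)-4-hydroxy-8,8-dimethyl-1-[(2R)-2-methylbutanoyl]-5,7-bis(3-methylbut-2-en-1-yl)-3-(3-oxobutyl)bicyclo[3.3.1]non-3-ene-2,9-dione
Conditions: methyl vinyl ketone (1.0 equiv), Et3N (cat.), THF, rt
Reagents that add atoms: methyl vinyl ketone, C=CC(C)=O
Why: Michael addition of the cyclic 1,3-diketone through C3, its only enolisable carbon, to one equivalent of methyl vinyl ketone should install the four-carbon chain.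

Step 11
Reactants: 19 (1S,5S,7R)-4-hydroxy-8,8-dimethyl-1-[(2R)-2-methylbutanoyl]-5,7-bis(3-methylbut-2-en-1-yl)-3-(3-oxobutyl)bicyclo[3.3.1]non-3-ene-2,9-dione
Product: 20 (1S,5S,7R)-4-hydroxy-3-(3-hydroxy-3-methylbutyl)-8,8-dimethyl-1-[(2R)-2-methylbutanoyl]-5,7-bis(3-methylbut-2-en-1-yl)bicyclo[3.3.1]non-3-ene-2,9-dione (target)
Conditions: MeMgBr (3.5 equiv), CeCl3, THF, −78 °C
Reagents that add atoms: methylmagnesium bromide, C[Mg]Br
Why: After deprotonation of the enol, the reagent from MeMgBr and CeCl3 should add only to the unhindered methyl ketone (1,2-addition), because the C9 and acyl ketones are flanked by quaternary or branched carbons and the enolate is unreactive, which gives the tertiary alcohol of the target.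

Compound list
1 | (R)-2-methylbutanoic acid | CC[C@@H](C)C(=O)O | starting material
2 | phloroglucinol (benzene-1,3,5-triol) | Oc1cc(O)cc(O)c1 | starting material
3 | (R)-2-methylbutanoyl chloride | CC[C@@H](C)C(Cl)=O | intermediate
4 | 2,4-bis[(2R)-2-methylbutanoyl]phloroglucinol | CC[C@@H](C)C(=O)c1c(O)cc(O)c(C(=O)[C@H](C)CC)c1O | intermediate
5 | 2,4-bis[(2R)-2-methylbutanoyl]-6-(3-methylbut-2-en-1-yl)phloroglucinol | CC[C@@H](C)C(=O)c1c(O)c(CC=C(C)C)c(O)c(C(=O)[C@H](C)CC)c1O | intermediate
6 | (S)-4-benzyloxazolidin-2-one | O=C1N[C@@H](Cc2ccccc2)CO1 | starting material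
7 | 3-methylbut-2-enoyl chloride | CC(C)=CC(Cl)=O | starting material
8 | (S)-4-benzyl-3-(3-methylbut-2-enoyl)oxazolidin-2-one | CC(C)=CC(=O)N1[C@@H](Cc2ccccc2)COC1=O | intermediate
9 | (S)-4-benzyl-3-[(2S)-5-methyl-2-(prop-1-en-2-yl)hex-4-enoyl]oxazolidin-2-one | O=C([C@@H](CC=C(C)C)C(C)=C)N1[C@@H](Cc2ccccc2)COC1=O | intermediate
10 | (S)-3-[(2S)-2-[1-(acetoxymercurio)-2-hydroxypropan-2-yl]-5-methylhex-4-enoyl]-4-benzyloxazolidin-2-one (both carbinol epimers) | O=C([C@@H](CC=C(C)C)C(C)(O)C[Hg]OC(C)=O)N1[C@@H](Cc2ccccc2)COC1=O | intermediate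
11 | (S)-4-benzyl-3-[(2S)-2-(2-hydroxypropan-2-yl)-5-methylhex-4-enoyl]oxazolidin-2-one | O=C([C@@H](CC=C(C)C)C(C)(C)O)N1[C@@H](Cc2ccccc2)COC1=O | intermediate
12 | (2R)-2-(2-hydroxypropan-2-yl)-5-methylhex-4-en-1-ol | OC[C@@H](CC=C(C)C)C(C)(C)O | intermediate
13 | (3S)-3-(iodomethyl)-2,6-dimethylhept-5-en-2-ol | IC[C@@H](CC=C(C)C)C(C)(C)O | intermediate
14 | 3,5-dihydroxy-4-[(2R)-2-(2-hydroxypropan-2-yl)-5-methylhex-4-en-1-yl]-2,6-bis[(2R)-2-methylbutanoyl]-4-(3-methylbut-2-en-1-yl)cyclohexa-2,5-dien-1-one | O=C1C(C(=O)[C@H](C)CC)=C(O)C(CC=C(C)C)(C[C@@H](CC=C(C)C)C(C)(C)O)C(O)=C1C(=O)[C@H](C)CC | intermediate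
15 | (1R,5S,7R)-4-hydroxy-8,8-dimethyl-1,3-bis[(2R)-2-methylbutanoyl]-5,7-bis(3-methylbut-2-en-1-yl)bicyclo[3.3.1]non-3-ene-2,9-dione | CC[C@@H](C)C(=O)[C@]12C(=O)C(C(=O)[C@H](C)CC)=C(O)[C@](CC=C(C)C)(C[C@@H](CC=C(C)C)C1(C)C)C2=O | intermediate
16 | (1R,5R,7R)-3-chloro-8,8-dimethyl-1,3-bis[(2R)-2-methylbutanoyl]-5,7-bis(3-methylbut-2-en-1-yl)bicyclo[3.3.1]nonane-2,4,9-trione (C3 epimers) | CC[C@@H](C)C(=O)[C@]12C(=O)C(Cl)(C(=O)[C@H](C)CC)C(=O)[C@](CC=C(C)C)(C[C@@H](CC=C(C)C)C1(C)C)C2=O | intermediate
17 | (1R,5S,7R)-3-chloro-4-hydroxy-8,8-dimethyl-1-[(2R)-2-methylbutanoyl]-5,7-bis(3-methylbut-2-en-1-yl)bicyclo[3.3.1]non-3-ene-2,9-dione | CC[C@@H](C)C(=O)[C@]12C(=O)C(Cl)=C(O)[C@](CC=C(C)C)(C[C@@H](CC=C(C)C)C1(C)C)C2=O | intermediate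
18 | (1S,5S,7R)-4-hydroxy-8,8-dimethyl-1-[(2R)-2-methylbutanoyl]-5,7-bis(3-methylbut-2-en-1-yl)bicyclo[3.3.1]non-3-ene-2,9-dione | CC[C@@H](C)C(=O)[C@]12C(=O)C=C(O)[C@](CC=C(C)C)(C[C@@H](CC=C(C)C)C1(C)C)C2=O | intermediate
19 | (1S,5S,7R)-4-hydroxy-8,8-dimethyl-1-[(2R)-2-methylbutanoyl]-5,7-bis(3-methylbut-2-en-1-yl)-3-(3-oxobutyl)bicyclo[3.3.1]non-3-ene-2,9-dione | CC[C@@H](C)C(=O)[C@]12C(=O)C(CCC(C)=O)=C(O)[C@](CC=C(C)C)(C[C@@H](CC=C(C)C)C1(C)C)C2=O | intermediate
20 | (1S,5S,7R)-4-hydroxy-3-(3-hydroxy-3-methylbutyl)-8,8-dimethyl-1-[(2R)-2-methylbutanoyl]-5,7-bis(3-methylbut-2-en-1-yl)bicyclo[3.3.1]non-3-ene-2,9-dione | CC[C@@H](C)C(=O)[C@]12C(=O)C(CCC(C)(C)O)=C(O)[C@](CC=C(C)C)(C[C@@H](CC=C(C)C)C1(C)C)C2=O | target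

Total step count: 11
Longest linear sequence: 9 steps (steps 3 to 11)

Steps most likely to fail

Step 8. The phenolate may be alkylated on oxygen, the SN2 displacement at the β-branched iodide may be slow, and after C-alkylation the C8 cation may be trapped by an enol oxygen or lose a proton faster than the weakly nucleophilic acyl-bearing carbon bonds to it. Fallback: the two bond formations are uncoupled and ring B is closed on silyl enol ethers. Setting out from 14, isolated after the alkylation stage, silylation of all three hydroxyl groups (Me3SiCl, Et3N, CH2Cl2) would give the tris(trimethylsilyl) ether F1. Me3SiOTf (cat.) at −78 °C would ionise the tertiary silyl ether, and a silyl enol ether carbon would close ring B in a Mukaiyama–Reetz SN1 alkylation, a carbon-selective manifold, to give the 4-O-trimethylsilyl enol ether F2. Aqueous acid removes the silyl group and the route is rejoined at 15.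

Step 9. Chlorine may be transferred to the prenyl double bonds, or methoxide may open ring A at C2 or C4 instead of removing the C3 acyl group. Fallback: Regitz deacylative diazo transfer in place of the halogenative retro-Claisen cleavage. Setting out from 15, 4-acetamidobenzenesulfonyl azide and Et3N in MeCN would move the C3 acyl group onto the sulfonamide nitrogen and give the 3-diazo trione F3. Si–H insertion with Et3SiH catalysed by Rh2(OAc)4 would give, after 1,3-silyl shift, the triethylsilyl enol ether F4, whose hydrolysis on work-up rejoins the route at 18.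

Step 5. The mercuration may not discriminate well enough between the isopropenyl and prenyl groups, or the imide carbonyl may take part in opening the mercurinium ion. Fallback: the tertiary alcohol is built by methyl addition to an ester instead of alkene hydration, so that no choice between two alkenes is needed. Setting out from 6, acylation with commercial 5-methylhex-4-enoic acid through its mixed anhydride with pivalic acid F5 (pivaloyl chloride, Et3N; then 6, LiCl) would give the imide F6. Its enolate formed with TiCl4 and i-Pr2NEt in CH2Cl2 would be hydroxymethylated by 1,3,5-trioxane on the face opposite the benzyl group to give the hydroxymethyl imide F7. Sm(OTf)3 (cat.) in MeOH would release the methyl ester F8, and excess MeMgBr would convert the ester into the tertiary alcohol, rejoining the route at 12.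

Further compounds
F1 | step 8 | 2,6-bis[(2R)-2-methylbutanoyl]-4-(3-methylbut-2-en-1-yl)-4-[(2R)-5-methyl-2-[2-(trimethylsilyloxy)propan-2-yl]hex-4-en-1-yl]-3,5-bis(trimethylsilyloxy)cyclohexa-2,5-dien-1-one | O=C1C(C(=O)[C@H](C)CC)=C(O[Si](C)(C)C)C(CC=C(C)C)(C[C@@H](CC=C(C)C)C(C)(C)O[Si](C)(C)C)C(O[Si](C)(C)C)=C1C(=O)[C@H](C)CC
F2 | step 8 | (1R,5S,7R)-8,8-dimethyl-1,3-bis[(2R)-2-methylbutanoyl]-5,7-bis(3-methylbut-2-en-1-yl)-4-(trimethylsilyloxy)bicyclo[3.3.1]non-3-ene-2,9-dione | CC[C@@H](C)C(=O)[C@]12C(=O)C(C(=O)[C@H](C)CC)=C(O[Si](C)(C)C)[C@](CC=C(C)C)(C[C@@H](CC=C(C)C)C1(C)C)C2=O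
F3 | step 9 | (1R,5R,7R)-3-diazo-8,8-dimethyl-1-[(2R)-2-methylbutanoyl]-5,7-bis(3-methylbut-2-en-1-yl)bicyclo[3.3.1]nonane-2,4,9-trione | CC[C@@H](C)C(=O)[C@]12C(=O)C(=[N+]=[N-])C(=O)[C@](CC=C(C)C)(C[C@@H](CC=C(C)C)C1(C)C)C2=O
F4 | step 9 | (1S,5S,7R)-8,8-dimethyl-1-[(2R)-2-methylbutanoyl]-5,7-bis(3-methylbut-2-en-1-yl)-4-(triethylsilyloxy)bicyclo[3.3.1]non-3-ene-2,9-dione | CC[C@@H](C)C(=O)[C@]12C(=O)C=C(O[Si](CC)(CC)CC)[C@](CC=C(C)C)(C[C@@H](CC=C(C)C)C1(C)C)C2=O
F5 | step 5 | 5-methylhex-4-enoic pivalic anhydride | CC(C)=CCCC(=O)OC(=O)C(C)(C)C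
F6 | step 5 | (S)-4-benzyl-3-(5-methylhex-4-enoyl)oxazolidin-2-one | CC(C)=CCCC(=O)N1[C@@H](Cc2ccccc2)COC1=O
F7 | step 5 | (S)-4-benzyl-3-[(2R)-2-(hydroxymethyl)-5-methylhex-4-enoyl]oxazolidin-2-one | OC[C@@H](CC=C(C)C)C(=O)N1[C@@H](Cc2ccccc2)COC1=O
F8 | step 5 | methyl (2R)-2-(hydroxymethyl)-5-methylhex-4-enoate | OC[C@@H](CC=C(C)C)C(=O)OC
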